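**Retrosynthetic overview**
1. Target 21 ⇐ 20: the last bond made is C–O, a catalyst-controlled epoxidation of the distal Z-olefin C3=C4 (oxirane formed last; sets C3 and C4).
2. 20 ⇐ 17: N–O cleavage, preceded by hydro-hydroxymethylation of a macrocyclic ynone (C8–C19; sets 7Z).
3. 17 ⇐ 16: intramolecular Horner–Wadsworth–Emmons olefination at C1=C2 closes the 14-membered carbocycle first; 16 comes from triol 15 by one triple oxidation.
4. 15 ⇐ 13 + 8: acetylide/aldehyde union at C8–C9; 13 comes from neryl acetate, which supplies the 3Z olefin.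
5. 8 ⇐ (R)-citronellal: C12 from the chiral pool, C13–O by enamine-catalysed α-oxyamination (the aminoxy group also protects), C1 and the isopropyl group from an isobutylphosphonate.

Assumption: ring locants follow cembrane numbering (C1 carries the isopropyl group, C8 carries C19H2OH, C9 and C14 are the ketones), "TMP-oxy" means (2,2,6,6-tetramethylpiperidin-1-yl)oxy, and the L-series Shi ketone is bought or made from L-sorbose.

**Route**

Step 1
Reactants: 1 (R)-citronellal
Product: 2 (2S,3R)-3,7-dimethyl-2-(TMP-oxy)oct-6-enal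
Conditions: TEMPO (1.5 equiv), (5S)-5-benzyl-2,2,3-trimethylimidazolidin-4-one·TFA (20 mol %), CuCl2·2H2O (10 mol %), air, acetone, −10 °C to rt
Reagents that add atoms: TEMPO, CC1(C)CCCC(C)(C)N1[O]
Why: Enamine-catalysed α-oxyamination of an aldehyde, in which the benzyl group of the (5S)-imidazolidinone shields one face of the E-enamine so that the C13–O bond forms as 13S under catalyst control, while C12 (R) is carried over from citronellal and the TMP ether serves as the hydroxyl protecting group.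

Step 2
Reactants: 3 triethyl phosphite; 4 1-bromo-2-methylpropane
Product: 5 diethyl (2-methylpropyl)phosphonate
Conditions: neat, 150 °C, EtBr distilled off
Reagents that add atoms: none
Why: Michaelis–Arbuzov reaction of a primary bromide, driven by removal of bromoethane.

Step 3
Reactants: 5 diethyl (2-methylpropyl)phosphonate; 2 (2S,3R)-3,7-dimethyl-2-(TMP-oxy)oct-6-enal
Product: 7 diethyl [(5S,6R)-4-hydroxy-2,6,10-trimethyl-5-(TMP-oxy)undec-9-en-3-yl]phosphonate (C3/C4 epimer mixture), via lithiated phosphonate 6 (not isolated)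
Conditions: 5, nBuLi, THF, −78 °C; then 2, −78 °C; aq NH4Cl
Reagents that add atoms: none
Why: 1,2-Addition of an α-lithio alkylphosphonate to an aldehyde forms C14–C1, and the two new centres are left as a mixture because both are erased later (oxidation at C14, olefination at C1).

Step 4
Reactants: 7 diethyl [(5S,6R)-4-hydroxy-2,6,10-trimethyl-5-(TMP-oxy)undec-9-en-3-yl]phosphonate
Product: 8 diethyl [(5S,6R)-4-hydroxy-2,6-dimethyl-9-oxo-5-(TMP-oxy)nonan-3-yl]phosphonate
Conditions: K2OsO4·2H2O (2 mol %), NaIO4 (4 equiv), 2,6-lutidine, dioxane/H2O 3:1, rt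
Reagents that add atoms: sodium periodate (oxygen source through the catalytic osmium cycle), [Na+].[O-]I(=O)(=O)=O
Why: Lemieux–Johnson oxidative cleavage of the only C=C present gives the C9 aldehyde without touching a stereocentre.

Step 5
Reactants: 9 neryl acetate
Product: 11 (2Z)-3-methyl-6-oxohex-2-en-1-yl acetate, via epoxy acetate 10 (not isolated)
Conditions: mCPBA (1.05 equiv), CH2Cl2, 0 °C; then H5IO6, THF/H2O, 0 °C
Reagents that add atoms: mCPBA, O=C(OO)c1cccc(Cl)c1
Why: Prilezhaev epoxidation picks the electron-rich 6,7-olefin (the 2,3-olefin is deactivated by the allylic acetate) and periodic acid cleaves the epoxide to the C7 aldehyde, leaving the 2Z olefin (future C3=C4) untouched.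

Step 6
Reactants: 11 (2Z)-3-methyl-6-oxohex-2-en-1-yl acetate
Product: 13 (2Z)-3-methylhept-2-en-6-yn-1-ol, via enyne acetate 12 (not isolated)
Conditions: dimethyl (1-diazo-2-oxopropyl)phosphonate (1.3 equiv), K2CO3 (2.5 equiv), MeOH, 0 °C to rt
Reagents that add atoms: dimethyl (1-diazo-2-oxopropyl)phosphonate, COP(=O)(OC)C(=[N+]=[N-])C(C)=O
Why: Seyferth–Gilbert homologation in the Ohira–Bestmann version adds C8 as a terminal alkyne carbon and the same K2CO3/MeOH removes the acetate.

Step 7
Reactants: 13 (2Z)-3-methylhept-2-en-6-yn-1-ol; 8 diethyl [(5S,6R)-4-hydroxy-2,6-dimethyl-9-oxo-5-(TMP-oxy)nonan-3-yl]phosphonate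
Product: 15 diethyl [(5S,6R,14Z)-4,9,16-trihydroxy-2,6,14-trimethyl-5-(TMP-oxy)hexadec-14-en-10-yn-3-yl]phosphonate (epimer mixture at C3/C4/C9), via dilithio alkoxide acetylide 14 (not isolated)
Conditions: 13 (2.2 equiv), nBuLi (4.4 equiv), THF, −78 to −20 °C; then 8, −78 to −40 °C; aq NH4Cl (excess 13 recovered)
Reagents that add atoms: none
Why: 1,2-Addition of a lithium acetylide to an aldehyde forms C8–C9, one acetylide equivalent being spent on the free hydroxyl of 8, and the new carbinol centre is irrelevant because it is oxidised next.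

Step 8
Reactants: 15 diethyl [(5S,6R,14Z)-4,9,16-trihydroxy-2,6,14-trimethyl-5-(TMP-oxy)hexadec-14-en-10-yn-3-yl]phosphonate
Product: 16 diethyl [(5S,6R,14Z)-2,6,14-trimethyl-4,9,16-trioxo-5-(TMP-oxy)hexadec-14-en-10-yn-3-yl]phosphonate (C3 epimer mixture)
Conditions: Dess–Martin periodinane (1,1,1-triacetoxy-1,2-benziodoxol-3(1H)-one, 4 equiv), NaHCO3, CH2Cl2, 0 °C to rt
Reagents that add atoms: none
Why: Dess–Martin oxidation turns the allylic alcohol into the Z-enal, the propargylic alcohol into the ynone and the β-hydroxyphosphonate into the β-ketophosphonate in one operation, with bicarbonate buffering so that the Z-enal and C13 do not isomerise.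

Step 9
Reactants: 16 diethyl [(5S,6R,14Z)-2,6,14-trimethyl-4,9,16-trioxo-5-(TMP-oxy)hexadec-14-en-10-yn-3-yl]phosphonate
Product: 17 (1E,3Z,12R,13S)-4,12-dimethyl-1-(propan-2-yl)-13-(TMP-oxy)cyclotetradeca-1,3-dien-7-yne-9,14-dione
Conditions: Ba(OH)2·8H2O (activated, 0.9 equiv), THF/H2O 40:1, 1 mM, 0 °C to rt
Reagents that add atoms: none
Why: Intramolecular Horner–Wadsworth–Emmons olefination of the α-branched β-ketophosphonate with the enal closes the 14-membered ring at C1=C2 and gives the 1E enone (C3 trans to the acyl group) under thermodynamic control of the elimination.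

Step 10
Reactants: 17 (1E,3Z,12R,13S)-4,12-dimethyl-1-(propan-2-yl)-13-(TMP-oxy)cyclotetradeca-1,3-dien-7-yne-9,14-dione
Product: 19 (1E,3Z,7Z,12R,13S)-8-(hydroxymethyl)-4,12-dimethyl-1-(propan-2-yl)-13-(TMP-oxy)cyclotetradeca-1,3,7-triene-9,14-dione, via copper allenolate 18 (not isolated)
Conditions: [(Ph3P)CuH]6 (0.25 equiv), toluene, −40 °C; then CH2O (monomeric, THF solution, 5 equiv), −40 to −20 °C; aq NH4Cl
Reagents that add atoms: formaldehyde, C=O
Why: Proposed new method: hydride from [(Ph3P)CuH]6 adds to C7 of the ynone (far more electrophilic than the α-branched dienone) to give copper allenolate 18, whose C8 is hydroxymethylated by CH2O from outside the ring and anti to the C6 chain, so that C19 ends cis to H7 and C6 cis to C9 (7Z); the closest known reaction type is the reductive aldol of alkynones with this copper hydride (so far intramolecular) and the hydroalumination–aldol of ynones.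

Step 11
Reactants: 19 (1E,3Z,7Z,12R,13S)-8-(hydroxymethyl)-4,12-dimethyl-1-(propan-2-yl)-13-(TMP-oxy)cyclotetradeca-1,3,7-triene-9,14-dione
Product: 20 (1E,3Z,7Z,12R,13S)-13-hydroxy-8-(hydroxymethyl)-4,12-dimethyl-1-(propan-2-yl)cyclotetradeca-1,3,7-triene-9,14-dione
Conditions: Zn dust, AcOH/THF/H2O 3:1:1, rt
Reagents that add atoms: none
Why: Reductive N–O cleavage of the α-aminoxy ketone releases the C13 hydroxyl with retention because the C13–O bond is not touched, and simple enones are not reduced by zinc in acetic acid at room temperature.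

Step 12
Reactants: 20 (1E,3Z,7Z,12R,13S)-13-hydroxy-8-(hydroxymethyl)-4,12-dimethyl-1-(propan-2-yl)cyclotetradeca-1,3,7-triene-9,14-dione
Product: 21 (1E,3S,4R,7Z,12R,13S)-3,4-epoxy-13-hydroxy-8-(hydroxymethyl)-4,12-dimethyl-1-(propan-2-yl)cyclotetradeca-1,7-diene-9,14-dione (CNP0251075.1)
Conditions: 1,2:4,5-di-O-isopropylidene-β-L-erythro-2,3-hexodiulo-2,6-pyranose (ent-Shi ketone, 30 mol %), KHSO5 (as Oxone, 1.4 equiv), K2CO3, Bu4NHSO4, MeCN/CH2(OMe)2, aq Na2B4O7 buffer (pH about 10), 0 °C
Reagents that add atoms: potassium peroxymonosulfate, [K+].[O-]S(=O)(=O)OO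
Why: Proposed new method: the electrophilic chiral dioxirane made in situ from the L-series ketone should attack only the γ,δ-olefin C3=C4 (the one C=C not directly acylated) through a spiro transition state with the lone vinylic H3 in the hindered quadrant, which puts oxygen on the face giving 3S,4R (the mirror image of the sense in which the D-fructose ketone gives (R,R)-epoxides from trisubstituted olefins) and keeps the cis geometry by concerted transfer; the closest known reaction type is the Shi epoxidation of acyclic 2,4-dienoates at the distal olefin, not yet shown on a macrocyclic cross-conjugated dienone with a Z-trisubstituted distal olefin and a free α-ketol.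

**Compound list**
1 | (R)-citronellal, (3R)-3,7-dimethyloct-6-enal | CC(C)=CCC[C@@H](C)CC=O | starting material
2 | (2S,3R)-3,7-dimethyl-2-[(2,2,6,6-tetramethylpiperidin-1-yl)oxy]oct-6-enal | CC(C)=CCC[C@@H](C)[C@H](ON1C(C)(C)CCCC1(C)C)C=O | intermediate
3 | triethyl phosphite | CCOP(OCC)OCC | starting material
4 | 1-bromo-2-methylpropane | CC(C)CBr | starting material
5 | diethyl (2-methylpropyl)phosphonate | CC(C)CP(=O)(OCC)OCC | intermediate
6 | diethyl (1-lithio-2-methylpropyl)phosphonate | [Li]C(C(C)C)P(=O)(OCC)OCC | intermediate (not isolated)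
7 | diethyl [(5S,6R)-4-hydroxy-2,6,10-trimethyl-5-[(2,2,6,6-tetramethylpiperidin-1-yl)oxy]undec-9-en-3-yl]phosphonate, C3/C4 epimer mixture | CC(C)=CCC[C@@H](C)[C@H](ON1C(C)(C)CCCC1(C)C)C(O)C(C(C)C)P(=O)(OCC)OCC | intermediate
8 | diethyl [(5S,6R)-4-hydroxy-2,6-dimethyl-9-oxo-5-[(2,2,6,6-tetramethylpiperidin-1-yl)oxy]nonan-3-yl]phosphonate | O=CCC[C@@H](C)[C@H](ON1C(C)(C)CCCC1(C)C)C(O)C(C(C)C)P(=O)(OCC)OCC | intermediate
9 | neryl acetate, (2Z)-3,7-dimethylocta-2,6-dien-1-yl acetate | CC(C)=CCC/C(C)=C\COC(C)=O | starting material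
10 | (2Z)-5-(3,3-dimethyloxiran-2-yl)-3-methylpent-2-en-1-yl acetate (racemic at the oxirane) | CC1(C)OC1CC/C(C)=C\COC(C)=O | intermediate (not isolated)
11 | (2Z)-3-methyl-6-oxohex-2-en-1-yl acetate | O=CCC/C(C)=C\COC(C)=O | intermediate
12 | (2Z)-3-methylhept-2-en-6-yn-1-yl acetate | C#CCC/C(C)=C\COC(C)=O | intermediate (not isolated)
13 | (2Z)-3-methylhept-2-en-6-yn-1-ol | C#CCC/C(C)=C\CO | intermediate
14 | O,C-dilithio derivative of 13 (lithium alkoxide and lithium acetylide) | [Li]C#CCC/C(C)=C\CO[Li] | intermediate (not isolated)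
15 | diethyl [(5S,6R,14Z)-4,9,16-trihydroxy-2,6,14-trimethyl-5-[(2,2,6,6-tetramethylpiperidin-1-yl)oxy]hexadec-14-en-10-yn-3-yl]phosphonate, epimer mixture at C3/C4/C9 | OC/C=C(C)\CCC#CC(O)CC[C@@H](C)[C@H](ON1C(C)(C)CCCC1(C)C)C(O)C(C(C)C)P(=O)(OCC)OCC | intermediate
16 | diethyl [(5S,6R,14Z)-2,6,14-trimethyl-4,9,16-trioxo-5-[(2,2,6,6-tetramethylpiperidin-1-yl)oxy]hexadec-14-en-10-yn-3-yl]phosphonate, C3 epimer mixture | O=C/C=C(C)\CCC#CC(=O)CC[C@@H](C)[C@H](ON1C(C)(C)CCCC1(C)C)C(=O)C(C(C)C)P(=O)(OCC)OCC | intermediate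
17 | (1E,3Z,12R,13S)-4,12-dimethyl-1-(propan-2-yl)-13-[(2,2,6,6-tetramethylpiperidin-1-yl)oxy]cyclotetradeca-1,3-dien-7-yne-9,14-dione | CC(C)/C1=C\C=C(C)/CCC#CC(=O)CC[C@@H](C)[C@H](ON2C(C)(C)CCCC2(C)C)C1=O | intermediate
18 | copper allenolate of 17 (C7=C8=C9–O–Cu, Ph3P-ligated monovalent copper) | CC(C)/C1=C\C=C(C)/CCC=C=C(O[Cu])CC[C@@H](C)[C@H](ON2C(C)(C)CCCC2(C)C)C1=O | intermediate (not isolated)
19 | (1E,3Z,7Z,12R,13S)-8-(hydroxymethyl)-4,12-dimethyl-1-(propan-2-yl)-13-[(2,2,6,6-tetramethylpiperidin-1-yl)oxy]cyclotetradeca-1,3,7-triene-9,14-dione | CC(C)/C1=C\C=C(C)/CC/C=C(/CO)C(=O)CC[C@@H](C)[C@H](ON2C(C)(C)CCCC2(C)C)C1=O | intermediate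
20 | (1E,3Z,7Z,12R,13S)-13-hydroxy-8-(hydroxymethyl)-4,12-dimethyl-1-(propan-2-yl)cyclotetradeca-1,3,7-triene-9,14-dione | CC(C)/C1=C\C=C(C)/CC/C=C(/CO)C(=O)CC[C@@H](C)[C@H](O)C1=O | intermediate
21 | (1E,3S,4R,7Z,12R,13S)-3,4-epoxy-13-hydroxy-8-(hydroxymethyl)-4,12-dimethyl-1-(propan-2-yl)cyclotetradeca-1,7-diene-9,14-dione | CC(C)/C1=C\[C@@H]2O[C@]2(C)CC/C=C(/CO)C(=O)CC[C@@H](C)[C@H](O)C1=O | target

**Totals**
Total steps: 12. Longest linear sequence: 9 (steps 1, 3, 4, 7, 8, 9, 10, 11, 12).

**Three steps most likely to fail**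

Step 12 (proposed new step). The macrocycle's own facial bias may oppose the catalyst, and the free α-ketol is exposed to pH 10. Fallback with known chemistry, substrate-controlled and by a different mechanism: set out from 20 and treat it with NBS in THF/H2O at 0 °C. Anti addition puts bromine on C3 and hydroxyl on the tertiary C4, giving (1E,3R,4R,7Z,12R,13S)-3-bromo-4,13-dihydroxy-8-(hydroxymethyl)-4,12-dimethyl-1-(propan-2-yl)cyclotetradeca-1,7-diene-9,14-dione F5. K2CO3 in MeOH at 0 °C then closes the oxirane with inversion at C3, which comes back to the route at 21. This places oxygen on the face opposite to the one an electrophile attacks directly, so it complements a direct peracid or dioxirane epoxidation.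

Step 10 (proposed new step). Risks are protonation instead of aldol trapping, over-reduction of the new enone, and competing reduction of the dienone. Fallback with known chemistry: set out from 17 and add Bu3SnH with Pd(PPh3)4 (THF, 0 °C). Syn hydrostannation with tin α to the ketone gives (1E,3Z,7E,12R,13S)-4,12-dimethyl-1-(propan-2-yl)-13-(TMP-oxy)-8-(tributylstannyl)cyclotetradeca-1,3,7-triene-9,14-dione F3. I2 (CH2Cl2, 0 °C) converts it with retention into the (7E)-8-iodo analogue F4. Stille coupling of F4 with Bu3SnCH2OH (Pd(PPh3)4, dioxane, 80 °C) comes back to the route at 19.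

Step 9. The ynone may not survive the basic olefination (hydration, isomerisation to an allenone), and the Z-enal may isomerise. Fallback: set out from 16 and mask the alkyne with Co2(CO)8 (CH2Cl2, rt) as the Co2(CO)6 alkyne complex of 16 F1, which is no longer a Michael acceptor and is bent in a way that favours ring closure. The same Ba(OH)2 olefination gives the Co2(CO)6 alkyne complex of 17 F2. I2 in THF at 0 °C removes the cobalt and comes back to the route at 17.

**Further compounds**
F1 | step 9 | Co2(CO)6 alkyne complex of 16 (hexacarbonyl dicobalt bridging C7 and C8) | O=C/C=C(C)\CCC12C3(C(=O)CC[C@@H](C)[C@H](ON4C(C)(C)CCCC4(C)C)C(=O)C(C(C)C)P(=O)(OCC)OCC)[Co]1(=C=O)(=C=O)(=C=O)[Co]23(=C=O)(=C=O)=C=O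
F2 | step 9 | Co2(CO)6 alkyne complex of 17 (hexacarbonyl dicobalt bridging C7 and C8) | CC(C)/C1=C\C=C(C)/CCC23C4(C(=O)CC[C@@H](C)[C@H](ON5C(C)(C)CCCC5(C)C)C1=O)[Co]2(=C=O)(=C=O)(=C=O)[Co]34(=C=O)(=C=O)=C=O
F3 | step 10 | (1E,3Z,7E,12R,13S)-4,12-dimethyl-1-(propan-2-yl)-13-[(2,2,6,6-tetramethylpiperidin-1-yl)oxy]-8-(tributylstannyl)cyclotetradeca-1,3,7-triene-9,14-dione | CC(C)/C1=C\C=C(C)/CC/C=C(/[Sn](CCCC)(CCCC)CCCC)C(=O)CC[C@@H](C)[C@H](ON2C(C)(C)CCCC2(C)C)C1=O
F4 | step 10 | (1E,3Z,7E,12R,13S)-8-iodo-4,12-dimethyl-1-(propan-2-yl)-13-[(2,2,6,6-tetramethylpiperidin-1-yl)oxy]cyclotetradeca-1,3,7-triene-9,14-dione | CC(C)/C1=C\C=C(C)/CC/C=C(/I)C(=O)CC[C@@H](C)[C@H](ON2C(C)(C)CCCC2(C)C)C1=O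
F5 | step 12 | (1E,3R,4R,7Z,12R,13S)-3-bromo-4,13-dihydroxy-8-(hydroxymethyl)-4,12-dimethyl-1-(propan-2-yl)cyclotetradeca-1,7-diene-9,14-dione | CC(C)/C1=C\[C@@H](Br)[C@](C)(O)CC/C=C(/CO)C(=O)CC[C@@H](C)[C@H](O)C1=O
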